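# Total synthesis of 3α,6β,19-trihydroxylabda-8,13E-dien-15-oic acid (CNP0246116.2)

## Retrosynthetic overview
1. Feature: ring A (C1–C2–C3–C4–C5–C10) shares only the C5–C10 bond with ring B. Its two quaternary corners, C4 and C10, are joined by the unbranched C1–C2–C3 run, which carries only the axial 3α-OH. Cutting C2=C3 therefore leaves an intact ring B with an allyl arm on C10 and a vinyl arm on C4. The alkene is later oxidised from its open α face, because the β face lies under axial C19 and C20.
2. The 13E-enoic acid is made last from a C13 methyl ketone (Horner–Wadsworth–Emmons), which is carried as a dioxolane.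
3. C4, C5 and C6 come from a temporary 19,6β-γ-lactone on ring B. Convex-face methylation sets C4, iodolactonisation and deiodination set C6, and Ireland–Claisen rearrangement of a 7β-dienyl crotonate forms the C4–C5 bond and sets C5.
4. Ring B is the carbocycle of 2-methylcyclohexane-1,3-dione. The sequence is vinylogous ester, enantioselective decarboxylative allylation (C10), Stork–Danheiser side-chain addition (C8=C9), dehydrogenation and reagent-controlled C7 reduction.
5. Ring order: ring B is purchased, the temporary lactone ring is closed in step 10 and opened in step 13, and ring A is closed last in step 15.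

Key step: step 15

Locants are those of the labdane target: ring B = C5–C10, C17 on C8, C20 on C10, side chain C11–C16, C18/C19 on C4. β is the face of C20.

Assumption: the PHOX and oxazaborolidine catalysts follow their established sense of induction, in which the (S)-PHOX ligand gives (S)-2-allyl-2-methylcyclohexanone and the (S)-oxazaborolidine gives (R)-1-phenylethanol; if either runs the other way, the enantiomeric catalyst is used.

## Route

Step 1
Reactants: 1 2-methylcyclohexane-1,3-dione
Product: 2 3-isobutoxy-2-methylcyclohex-2-en-1-one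
Conditions: i-BuOH, p-TsOH·H2O (cat.), toluene, reflux, Dean–Stark trap
Reagents that add atoms: isobutanol, CC(C)CO
Why: Acid-catalysed vinylogous esterification of the enolised symmetric dione with removal of water can give only one enol ether and creates no stereocentre.

Step 2
Reactants: 2 3-isobutoxy-2-methylcyclohex-2-en-1-one; 3 allyl chloroformate
Product: 4 allyl 4-isobutoxy-3-methyl-2-oxocyclohex-3-ene-1-carboxylate (racemic)
Conditions: LiN(iPr)2 (2.1 equiv), toluene, −78 °C; then 3, −78 → 25 °C
Reagents that add atoms: allyl chloroformate (3), C=CCOC(=O)Cl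
Why: Kinetic deprotonation of a vinylogous ester occurs at the α′ carbon (future C10), and Claisen-type C-acylation of the lithium enolate in a weakly polar medium gives the β-keto ester, with the second equivalent of base covering the acidic product.

Step 3
Reactants: 4 allyl 4-isobutoxy-3-methyl-2-oxocyclohex-3-ene-1-carboxylate
Product: 5 allyl 4-isobutoxy-1,3-dimethyl-2-oxocyclohex-3-ene-1-carboxylate (racemic)
Conditions: MeI, Cs2CO3, MeCN, 50 °C
Reagents that add atoms: iodomethane, CI
Why: C-alkylation of the stabilised β-keto ester enolate installs C20, and the racemic quaternary centre does not matter because step 4 destroys and rebuilds it.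

Step 4
Reactants: 5 allyl 4-isobutoxy-1,3-dimethyl-2-oxocyclohex-3-ene-1-carboxylate
Product: 6 (6R)-6-allyl-3-isobutoxy-2,6-dimethylcyclohex-2-en-1-one
Conditions: Pd2(dba)3 (2.5 mol %), (R)-t-BuPHOX (6 mol %), toluene, 40 °C
Reagents that add atoms: none
Why: In this decarboxylative asymmetric allylic alkylation (Tsuji–Trost type, known for vinylogous esters of this kind), zerovalent palladium ionises the allyl ester, CO2 is lost, and both enantiomers converge on one prochiral enolate that is allylated inside the chiral ligand pocket, which sets C10 (R here, methyl β).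

Step 5
Reactants: 6 (6R)-6-allyl-3-isobutoxy-2,6-dimethylcyclohex-2-en-1-one; 7 2-(2-bromoethyl)-2-methyl-1,3-dioxolane
Product: 10 (4R)-4-allyl-2,4-dimethyl-3-[2-(2-methyl-1,3-dioxolan-2-yl)ethyl]cyclohex-2-en-1-one, via Grignard reagent 8 (not isolated), via bromomagnesium alkoxide 9 (not isolated)
Conditions: 7, Mg, THF, 25 °C; added to 6 + anhydrous CeCl3, THF, −78 → 0 °C; then 1 M HCl, 0 °C, short contact
Reagents that add atoms: 2-(2-bromoethyl)-2-methyl-1,3-dioxolane (7), CC1(CCBr)OCCO1; water, O
Why: In this Stork–Danheiser alkylative transposition the Grignard reagent, helped by oxophilic CeCl3, adds 1,2 to the hindered C9 carbonyl, and cold dilute acid ionises the tertiary 3-alkoxyallylic carbinol and hydrolyses the oxocarbenium ion to the C7 enone with the tetrasubstituted C8=C9 bond much faster than it attacks the dioxolane, leaving C10 untouched.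

Step 6
Reactants: 10 (4R)-4-allyl-2,4-dimethyl-3-[2-(2-methyl-1,3-dioxolan-2-yl)ethyl]cyclohex-2-en-1-one
Product: 11 (4S)-4-allyl-2,4-dimethyl-3-[2-(2-methyl-1,3-dioxolan-2-yl)ethyl]cyclohexa-2,5-dien-1-one
Conditions: LiN(iPr)2, THF, −78 °C; then PhS(Cl)=N-t-Bu, −78 °C
Reagents that add atoms: none
Why: In this Mukaiyama dehydrogenation, kinetic α′-deprotonation at C6, sulfur attack on the sulfinimidoyl chloride and syn elimination at −78 °C introduce C5=C6 without the heat or acid that would set off Cope or dienone–phenol migration of the C10 allyl group.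

Step 7
Reactants: 11 (4S)-4-allyl-2,4-dimethyl-3-[2-(2-methyl-1,3-dioxolan-2-yl)ethyl]cyclohexa-2,5-dien-1-one
Product: 12 (1S,4S)-4-allyl-2,4-dimethyl-3-[2-(2-methyl-1,3-dioxolan-2-yl)ethyl]cyclohexa-2,5-dien-1-ol (7β-OH, cis to C20)
Conditions: (R)-Me-CBS oxazaborolidine (0.3 equiv), catecholborane, toluene, −78 °C; basic work-up, Et3N-washed silica
Reagents that add atoms: none
Why: In this Corey–Bakshi–Shibata reduction the distant C10 methyl and allyl groups cannot bias the carbonyl faces, so the catalyst does it by treating the α-methylated C8=C9 arm as the large group and the unsubstituted C6=C5 arm as the small one, delivers hydride to the α face to set 7β-OH (7S), leaves the terminal alkene untouched by catecholborane at −78 °C, and converts any minor C10 enantiomer into a separable diastereomer.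

Step 8
Reactants: 12 (1S,4S)-dienol; 13 crotonic anhydride
Product: 14 (1S,4S)-4-allyl-2,4-dimethyl-3-[2-(2-methyl-1,3-dioxolan-2-yl)ethyl]cyclohexa-2,5-dien-1-yl (E)-but-2-enoate
Conditions: 13, Et3N, DMAP (cat.), CH2Cl2, 0 °C
Reagents that add atoms: crotonic anhydride (13), C/C=C/C(=O)OC(=O)/C=C/C
Why: DMAP-catalysed acylation under basic, non-ionising conditions keeps the acid-labile bis-allylic C7–O bond and its configuration, and any deconjugation to the but-3-enoate is harmless because both esters give the same dienolate.

Step 9
Reactants: 14 7β-dienyl crotonate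
Product: 17 2-[(1S,6S)-6-allyl-4,6-dimethyl-5-[2-(2-methyl-1,3-dioxolan-2-yl)ethyl]cyclohexa-2,4-dien-1-yl]but-3-enoic acid (C4 epimers), via silyl ketene acetal 15 (not isolated), via trimethylsilyl ester 16 (not isolated)
Conditions: LiN(iPr)2, Me3SiCl, THF/DMPU, −78 → 40 °C; then H2O, pH 5 buffer
Reagents that add atoms: chlorotrimethylsilane, C[Si](C)(C)Cl (stays only in 15 and 16)
Why: In this Ireland–Claisen rearrangement of an ester dienolate, γ-deprotonation and O-silylation give the ketene acetal, whose α-carbon (C4) bonds suprafacially to C5 on the β face from which C7–O departs, so C7 is relayed to C5 (C4 arm cis to C20, trans to the allyl arm), the disubstituted C5=C6 alkene reacts rather than the fully substituted C9 terminus, and C4 is left undefined because step 12 rebuilds it.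

Step 10
Reactants: 17 diene acid
Product: 18 7α-iodo-19,6β-lactone of ring B (cis-fused γ-lactone; O on C6β, C4 bearing H and vinyl, C8=C9 retained)
Conditions: I2, NaHCO3, MeCN, 0 °C, dark; crude product used at once
Reagents that add atoms: iodine, [I][I]
Why: In this iodolactonisation iodine binds all alkenes reversibly but only C6=C7 has the carboxylate within reach of a five-membered anti-periplanar opening, so O–C6 forms on the β face (cis to C4, setting C6) with iodine α on C7, whereas the vinyl and allyl groups would need four- or seven-membered rings and attack at C7 a bridged δ-lactone, and any allylic drift of the iodide is harmless because step 11 passes through one common allyl radical.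

Step 11
Reactants: 18 7α-iodo-19,6β-lactone
Product: 19 19,6β-lactone of ring B with C7H2 (C4 bearing H and vinyl, C4 epimers)
Conditions: Bu3SnH (0.3 M), Et3B/air (cat.), toluene, 0 °C
Reagents that add atoms: none
Why: In this radical-chain dehalogenation, iodine abstraction gives the C7–C8–C9 allyl radical, which takes hydrogen at the less hindered secondary terminus C7 and so keeps the tetrasubstituted C8=C9 alkene, while the low temperature and high stannane concentration outrun cyclisation onto the vinyl group.

Step 12
Reactants: 19 19,6β-lactone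
Product: 20 4-methyl-4-vinyl-19,6β-lactone of ring B (C18 methyl on the convex face cis to H5 and H6; vinyl on the concave face towards C10)
Conditions: LiN(iPr)2, THF/DMPU, −78 °C; then MeI, −78 → −20 °C
Reagents that add atoms: iodomethane, CI
Why: In this deconjugative α-alkylation of a lactone dienolate, the α-vinyl lactone (or its ethylidene tautomer) gives one planar dienolate that is methylated at Cα from the convex face of the cis-fused bicycle because C10 and its substituents cover the concave face, which sets the C4 quaternary centre with C18 α and the vinyl group pointing at C10.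

Step 13
Reactants: 20 4-methyl-4-vinyl-19,6β-lactone
Product: 21 6β,19-diol of ring B (C5 bearing the C(CH3)(CH2OH)(CH=CH2) group)
Conditions: LiAlH4, THF, 0 °C → reflux
Reagents that add atoms: none
Why: Hydride reduction of the neopentyl lactone to the diol touches no stereocentre and leaves the ketal and the three alkenes alone.

Step 14
Reactants: 21 6β,19-diol
Product: 22 6β,19-bis(tert-butyldimethylsilyl) ether of ring B with the C10 allyl and C4 vinyl arms (metathesis precursor)
Conditions: TBSOTf (3 equiv), 2,6-lutidine, CH2Cl2, −78 → 0 °C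
Reagents that add atoms: tert-butyldimethylsilyl triflate, CC(C)(C)[Si](C)(C)OS(=O)(=O)C(F)(F)F
Why: A silyl triflate with a hindered base silylates both the neopentyl primary and the crowded secondary alcohol under conditions too cold and short to disturb the dioxolane.

Step 15
Reactants: 22 ring B diene (C10 allyl, C4 vinyl)
Product: 23 trans-fused labda-2,8-diene: 6β,19-bis(TBS) ether, C13 dioxolane
Conditions: second-generation Grubbs catalyst RuCl2(=CHPh)(PCy3)(H2IMes) (5–10 mol %), toluene (2 mM), 80 °C, argon sparge
Reagents that add atoms: none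
Why: The benzylidene first exchanges with the unhindered allyl terminus on C10 to put ruthenium on C2, this carbene adds intramolecularly to the neopentyl C4 vinyl group, and cycloreversion of the ruthenacyclobutane forms C2=C3 and a methylidene that carries the chain while ethene is swept out. The closest known reaction type is ring-closing metathesis of 1,7-dienes to cyclohexenes with one alkene on a quaternary carbon. Ring A closes as a six-membered ring by alkene metathesis, with both alkene carbons ending inside the ring, across the trans-diequatorial C10–C1 and C5–C4 bonds of ring B, so the trans-decalin chair is already laid out in 22. No stereocentre is made: C4, C5, C6 and C10 are not touched, and the new alkene can only be cis in a six-membered ring. The step needs chemoselectivity among three alkenes and against oligomerisation, and this is secured because the tetrasubstituted C8=C9 bond cannot bind the carbene and the hindered vinyl group does not homodimerise, so at high dilution cyclisation is the only productive outlet.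

Step 16
Reactants: 23 labda-2,8-diene
Product: 24 2α,3α-diol
Conditions: OsO4 (5 mol %), NMO, acetone/H2O, 25 °C
Reagents that add atoms: osmium tetroxide, O=[Os](=O)(=O)=O; N-methylmorpholine N-oxide, C[N+]1([O-])CCOCC1; water, O
Why: In this catalytic syn dihydroxylation OsO4 adds to the only accessible alkene from the α face, because axial C19 and C20 roof the β face and the tetrasubstituted C8=C9 bond next to C10 is too hindered, which sets the axial 3α-OH together with the sacrificial equatorial 2α-OH.

Step 17
Reactants: 24 2α,3α-diol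
Product: 25 2α-O-(phenoxythiocarbonyl) 3α-alcohol
Conditions: PhOC(S)Cl (1.1 equiv), pyridine, CH2Cl2, 0 °C
Reagents that add atoms: O-phenyl chlorothionoformate, ClC(=S)Oc1ccccc1
Why: Kinetic acylation picks the equatorial, unhindered 2α-OH over the axial 3α-OH that is neopentyl to C4, and one equivalent of reagent without DMAP limits closure to the cyclic thionocarbonate.

Step 18
Reactants: 25 2α-thionocarbonate
Product: 26 3α-alcohol (C2H2), 6β,19-bis(TBS) ether, C13 dioxolane
Conditions: Bu3SnH, AIBN (cat.), toluene, 90 °C
Reagents that add atoms: none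
Why: In this Barton–McCombie deoxygenation the stannyl radical adds to C=S, the secondary C2 radical is released and reduced, and the free 3α-OH, silyl ethers, ketal and C8=C9 bond are inert to the neutral chain.

Step 19
Reactants: 26 3α-alcohol ketal
Product: 27 C13 methyl ketone (14,15-dinorlabd-8-en-13-one; 3α-OH, 6β,19-bis(TBS) ether)
Conditions: PPTS (cat.), acetone/H2O, 50 °C
Reagents that add atoms: water, O
Why: Mild acid-catalysed ketal hydrolysis frees the methyl ketone, while the hindered TBS ethers survive a pyridinium acid.

Step 20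
Reactants: 27 C13 methyl ketone; 28 triethyl phosphonoacetate
Product: 29 ethyl (13E)-3α-hydroxy-6β,19-bis(TBS-oxy)labda-8,13-dien-15-oate
Conditions: 28, NaH, THF, 0 °C; then 27, 0 → 50 °C; E isomer separated on silica
Reagents that add atoms: triethyl phosphonoacetate (28), CCOC(=O)CP(=O)(OCC)OCC
Why: Horner–Wadsworth–Emmons olefination of the unhindered methyl ketone under equilibrating conditions favours the E enoate (ester trans to the larger C12 chain), the 3α-alkoxide formed by excess base is a spectator, and the minor Z isomer is removed by chromatography.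

Step 21
Reactants: 29 bis(TBS) ethyl ester
Product: 30 ethyl (13E)-3α,6β,19-trihydroxylabda-8,13-dien-15-oate
Conditions: HF·pyridine, THF/pyridine, 0 → 25 °C
Reagents that add atoms: none
Why: Fluoride-driven Si–O cleavage in a buffered medium removes both silyl ethers, including the crowded 6β one, without touching the enoate or the C8=C9 bond.

Step 22
Reactants: 30 triol ethyl ester
Product: 31 (13E)-3α,6β,19-trihydroxylabda-8,13-dien-15-oic acid, (3R,4S,5R,6R,10S), the target
Conditions: LiOH, THF/MeOH/H2O, 40 °C; then 1 M HCl to pH 3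
Reagents that add atoms: lithium hydroxide, [Li+].[OH-]
Why: Saponification of the conjugated ethyl ester followed by careful acidification gives the free acid with no stereocentre or alkene geometry at risk.

## Compound list
1 | 2-methylcyclohexane-1,3-dione | CC1C(=O)CCCC1=O | starting material
2 | 3-isobutoxy-2-methylcyclohex-2-en-1-one | CC1=C(OCC(C)C)CCCC1=O | intermediate
3 | allyl chloroformate | C=CCOC(=O)Cl | starting material
4 | allyl 4-isobutoxy-3-methyl-2-oxocyclohex-3-ene-1-carboxylate (racemic) | CC1=C(OCC(C)C)CCC(C(=O)OCC=C)C1=O | intermediate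
5 | allyl 4-isobutoxy-1,3-dimethyl-2-oxocyclohex-3-ene-1-carboxylate (racemic) | CC1=C(OCC(C)C)CCC(C)(C(=O)OCC=C)C1=O | intermediate
6 | (6R)-6-allyl-3-isobutoxy-2,6-dimethylcyclohex-2-en-1-one | CC1=C(OCC(C)C)CC[C@](C)(CC=C)C1=O | intermediate
7 | 2-(2-bromoethyl)-2-methyl-1,3-dioxolane | CC1(CCBr)OCCO1 | starting material
8 | [2-(2-methyl-1,3-dioxolan-2-yl)ethyl]magnesium bromide | CC1(CC[Mg]Br)OCCO1 | intermediate (not isolated)
9 | bromomagnesium alkoxide of the C9 tertiary carbinol (1,2-adduct of 8 to 6; C9 epimers) | CC1=C(OCC(C)C)CC[C@](C)(CC=C)C1(O[Mg]Br)CCC2(C)OCCO2 | intermediate (not isolated)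
10 | (4R)-4-allyl-2,4-dimethyl-3-[2-(2-methyl-1,3-dioxolan-2-yl)ethyl]cyclohex-2-en-1-one | CC1=C(CCC2(C)OCCO2)[C@@](C)(CC=C)CCC1=O | intermediate
11 | (4S)-4-allyl-2,4-dimethyl-3-[2-(2-methyl-1,3-dioxolan-2-yl)ethyl]cyclohexa-2,5-dien-1-one | CC1=C(CCC2(C)OCCO2)[C@@](C)(CC=C)C=CC1=O | intermediate
12 | (1S,4S)-4-allyl-2,4-dimethyl-3-[2-(2-methyl-1,3-dioxolan-2-yl)ethyl]cyclohexa-2,5-dien-1-ol (7β-OH) | CC1=C(CCC2(C)OCCO2)[C@@](C)(CC=C)C=C[C@@H]1O | intermediate
13 | crotonic anhydride | C/C=C/C(=O)OC(=O)/C=C/C | starting material
14 | (E)-but-2-enoate of 12 (7β-dienyl crotonate) | CC1=C(CCC2(C)OCCO2)[C@@](C)(CC=C)C=C[C@@H]1OC(=O)/C=C/C | intermediate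
15 | 1-(trimethylsilyloxy)buta-1,3-dienyl ether of 12 (silyl ketene acetal) | CC1=C(CCC2(C)OCCO2)[C@@](C)(CC=C)C=C[C@@H]1OC(O[Si](C)(C)C)=CC=C | intermediate (not isolated)
16 | trimethylsilyl ester of 17 (C4 epimers) | CC1=C(CCC2(C)OCCO2)[C@@](C)(CC=C)[C@H](C(C=C)C(=O)O[Si](C)(C)C)C=C1 | intermediate (not isolated)
17 | 2-[(1S,6S)-6-allyl-4,6-dimethyl-5-[2-(2-methyl-1,3-dioxolan-2-yl)ethyl]cyclohexa-2,4-dien-1-yl]but-3-enoic acid (C4 epimers) | CC1=C(CCC2(C)OCCO2)[C@@](C)(CC=C)[C@H](C(C=C)C(=O)O)C=C1 | intermediate
18 | 7α-iodo-19,6β-lactone of ring B (C4 epimers) | CC1=C(CCC2(C)OCCO2)[C@@](C)(CC=C)[C@@H]3C(C=C)C(=O)O[C@@H]3[C@H]1I | intermediate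
19 | 19,6β-lactone of ring B, C4 bearing H and vinyl (C4 epimers) | CC1=C(CCC2(C)OCCO2)[C@@](C)(CC=C)[C@@H]3C(C=C)C(=O)O[C@@H]3C1 | intermediate
20 | 4-methyl-4-vinyl-19,6β-lactone of ring B (C18 cis to H5) | CC1=C(CCC2(C)OCCO2)[C@@](C)(CC=C)[C@@H]3[C@](C)(C=C)C(=O)O[C@@H]3C1 | intermediate
21 | 6β,19-diol of ring B with C10 allyl and C4 vinyl arms | CC1=C(CCC2(C)OCCO2)[C@@](C)(CC=C)[C@H]([C@@](C)(CO)C=C)[C@H](O)C1 | intermediate
22 | 6β,19-bis(TBS) ether of 21 (metathesis precursor) | CC1=C(CCC3(C)OCCO3)[C@@](C)(CC=C)[C@H]([C@@](C)(CO[Si](C)(C)C(C)(C)C)C=C)[C@H](O[Si](C)(C)C(C)(C)C)C1 | intermediate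
23 | trans-fused 2-ene bicycle (labda-2,8-diene; 6β,19-bis(TBS) ether, C13 dioxolane) | CC1=C(CCC3(C)OCCO3)[C@@]2(C)CC=C[C@](C)(CO[Si](C)(C)C(C)(C)C)[C@@H]2[C@H](O[Si](C)(C)C(C)(C)C)C1 | intermediate
24 | 2α,3α-diol of 23 | CC1=C(CCC3(C)OCCO3)[C@@]2(C)C[C@@H](O)[C@@H](O)[C@](C)(CO[Si](C)(C)C(C)(C)C)[C@@H]2[C@H](O[Si](C)(C)C(C)(C)C)C1 | intermediate
25 | 2α-O-(phenoxythiocarbonyl) derivative of 24 | CC1=C(CCC3(C)OCCO3)[C@@]2(C)C[C@@H](OC(=S)Oc4ccccc4)[C@@H](O)[C@](C)(CO[Si](C)(C)C(C)(C)C)[C@@H]2[C@H](O[Si](C)(C)C(C)(C)C)C1 | intermediate
26 | 3α-alcohol, 6β,19-bis(TBS) ether, C13 dioxolane | CC1=C(CCC3(C)OCCO3)[C@@]2(C)CC[C@@H](O)[C@](C)(CO[Si](C)(C)C(C)(C)C)[C@@H]2[C@H](O[Si](C)(C)C(C)(C)C)C1 | intermediate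
27 | C13 methyl ketone, 3α-OH, 6β,19-bis(TBS) ether | CC1=C(CCC(C)=O)[C@@]2(C)CC[C@@H](O)[C@](C)(CO[Si](C)(C)C(C)(C)C)[C@@H]2[C@H](O[Si](C)(C)C(C)(C)C)C1 | intermediate
28 | triethyl phosphonoacetate | CCOC(=O)CP(=O)(OCC)OCC | starting material
29 | ethyl (13E)-3α-hydroxy-6β,19-bis(TBS-oxy)labda-8,13-dien-15-oate | CC1=C(CC/C(C)=C/C(=O)OCC)[C@@]2(C)CC[C@@H](O)[C@](C)(CO[Si](C)(C)C(C)(C)C)[C@@H]2[C@H](O[Si](C)(C)C(C)(C)C)C1 | intermediate
30 | ethyl (13E)-3α,6β,19-trihydroxylabda-8,13-dien-15-oate | CC1=C(CC/C(C)=C/C(=O)OCC)[C@@]2(C)CC[C@@H](O)[C@](C)(CO)[C@@H]2[C@H](O)C1 | intermediate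
31 | (13E)-3α,6β,19-trihydroxylabda-8,13-dien-15-oic acid | CC1=C(CC/C(C)=C/C(=O)O)[C@@]2(C)CC[C@@H](O)[C@](C)(CO)[C@@H]2[C@H](O)C1 | target

## Step count and risks
Total step count: 22. Longest linear sequence: 22 steps (from 1).

**Step 15 (ring closure).**
- What may go wrong: the carbene formed at the allyl arm may fail to engage the neopentyl vinyl group, because the two bulky silyl ethers disfavour the rotamer about C4–C5 that points the vinyl group at C1. Oligomerisation or alkene isomerisation would then take over.
- Fallback: set out from lactone 20, in which the five-membered ring freezes that rotamer and the neighbouring groups are small. The same ruthenium catalyst closes C2=C3 to the tricyclic 2-ene 19,6β-lactone F1. LiAlH4 opens it to the 2-ene 6β,19-diol F2. TBSOTf/2,6-lutidine then gives 23, where the route is rejoined.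

**Step 10 (lactonisation of the conjugated diene).**
- What may go wrong: allylic stabilisation may divert the oxygen to C7, or the allylic iodide may ionise and decompose before it is reduced.
- Fallback: set out from acid 17 and activate the diene with a metal instead of a halonium ion, using Pd(OAc)2 (cat.), LiCl and 1,4-benzoquinone in acetone/AcOH at 25 °C. Divalent palladium binds the diene on the α face and the carboxylate attacks the diene terminus C6 anti to the metal, which is the polarity-matched position, to give a C7–C9 π-allyl complex. Chloride opens this complex to the 7β-chloro-19,6β-lactone F3. Bu3SnH/AIBN then reduces F3 through the same allyl radical to 19, where the route is rejoined.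

**Step 7 (C7 reduction).**
- What may go wrong: facial selectivity may be poor because both carbonyl flanks are sp2 carbons, and material may be lost through ionisation of the bis-allylic alcohol during work-up.
- Fallback: set out from 11 and give up reagent control. Luche reduction (NaBH4, CeCl3·7H2O, MeOH, −78 °C) gives 12 together with the 7α-dienol F4. The two epimers are separated on base-washed silica, and F4 is returned to 11 with MnO2 and recycled. The route is rejoined at 12.

## Further compounds
F1 | step 15 | tricyclic labda-2,8-dien-19,6β-olide, C13 dioxolane | CC1=C(CCC3(C)OCCO3)[C@@]2(C)CC=C[C@@]4(C)[C@@H]2[C@H](OC4=O)C1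
F2 | step 15 | labda-2,8-diene-6β,19-diol, C13 dioxolane | CC1=C(CCC3(C)OCCO3)[C@@]2(C)CC=C[C@](C)(CO)[C@@H]2[C@H](O)C1
F3 | step 10 | 7β-chloro-19,6β-lactone of ring B (C4 epimers) | CC1=C(CCC2(C)OCCO2)[C@@](C)(CC=C)[C@@H]3C(C=C)C(=O)O[C@@H]3[C@@H]1Cl
F4 | step 7 | (1R,4S)-4-allyl-2,4-dimethyl-3-[2-(2-methyl-1,3-dioxolan-2-yl)ethyl]cyclohexa-2,5-dien-1-ol (7α-OH) | CC1=C(CCC2(C)OCCO2)[C@@](C)(CC=C)C=C[C@H]1O
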